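## Retrosynthetic overview

1. Target 17 ⇐ biaryl 16 by mild acid unmasking; 16 ⇐ Suzuki–Miyaura union of the two halves at C7–C7′ (last C–C bond).
2. Both halves ⇐ one racemic oxabenzonorbornadiene 7. The key bond, C2–C(=O)CH3, is made by anti-SN2′ attack of an acetyl anion equivalent (1-ethoxyvinyl Grignard 9, from ethyl vinyl ether) on the bridged allylic ether.
3. With a chiral copper catalyst this opening is a kinetic resolution: (1R,4S)-7 gives the (1S,2R) half 10, both stereocentres at once. The unreacted enantiomer is opened achirally, oxidised and aromatised to the achiral half 14.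
4. 7 ⇐ aryne from 2-bromo-5-fluorophenol + 3-methylfuran, [4+2].
5. Ring order: benzene ring bought → second six-membered ring by aryne cycloaddition → bridge opened (dihydronaphthalene) or opened and aromatised (naphthalene) → biaryl.

Assumption: the acetal carbon of the 1-ethoxyethyl group is an uncontrolled, traceless stereocentre (about 1:1) and is left undefined in names and SMILES. The hand of ligand L that consumes (1R,4S)-7 is taken as (S,S,S), to be confirmed in a pilot run (otherwise its antipode is used).

## Route

Step 1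
Reactants: 1 2-bromo-5-fluorophenol; 2 ethyl vinyl ether
Product: 3 1-bromo-2-(1-ethoxyethoxy)-4-fluorobenzene
Conditions: 2 (3 equiv), pyridinium p-toluenesulfonate (2 mol%), CH2Cl2, 0 → 20 °C
Reagents that add atoms: none
Why: Acid-catalysed addition of the phenol to the vinyl ether (acetal protection) gives an ether that survives amide bases, organometallics and aqueous base and falls off in dilute acid in the last step.

Step 2
Reactants: 3 1-bromo-2-(1-ethoxyethoxy)-4-fluorobenzene; 4 3-methylfuran
Product: 7 rac-(1R,4S)-6-bromo-5-(1-ethoxyethoxy)-2-methyl-1,4-dihydro-1,4-epoxynaphthalene, via [3-bromo-2-(1-ethoxyethoxy)-6-fluorophenyl]lithium 5 (not isolated), via 4-bromo-3-(1-ethoxyethoxy)benzyne 6 (not isolated)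
Conditions: lithium 2,2,6,6-tetramethylpiperidide (1.2 equiv), THF, −78 °C; 4 (5 equiv), −78 → 20 °C
Reagents that add atoms: none
Why: Directed ortho-lithiation at the C–H flanked by OR and F, loss of LiF and aryne Diels–Alder reaction with the furan; the more nucleophilic furan C2 (next to methyl) should bond to the aryne carbon remote from the alkoxy group, but the bias is expected to be only modest (estimated about 2:1), so the 3-methyl isomer is removed by chromatography here or, if inseparable, after step 4; the two bridgeheads are necessarily cis and racemic.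

Step 3
Reactants: 2 ethyl vinyl ether
Product: 9 bromo(1-ethoxyethenyl)magnesium, via (1-ethoxyethenyl)lithium 8 (not isolated)
Conditions: t-BuLi (0.95 equiv), THF (minimum volume), −78 → 0 °C; MgBr2·OEt2 (1.0 equiv), −78 → 0 °C; titrated stock solution, kept at −20 °C under argon and used for steps 4 and 5
Reagents that add atoms: magnesium bromide (as its diethyl etherate), Br[Mg]Br
Why: α-Deprotonation of the vinyl ether at the oxygen-bearing sp2 carbon by t-BuLi followed by lithium-to-magnesium transmetalation gives the 1-ethoxyvinyl Grignard reagent, a masked acetyl anion, in one batch that serves both ring openings.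

Step 4
Reactants: 7 rac-(1R,4S)-6-bromo-5-(1-ethoxyethoxy)-2-methyl-1,4-dihydro-1,4-epoxynaphthalene (1.0 equiv); 9 bromo(1-ethoxyethenyl)magnesium (0.55 equiv)
Product: 10 (1S,2R)-7-bromo-2-(1-ethoxyethenyl)-8-(1-ethoxyethoxy)-3-methyl-1,2-dihydronaphthalen-1-ol
Conditions: CuBr·SMe2 (5 mol%), (S,S,S)-L [O,O′-((S)-1,1′-binaphthalene-2,2′-diyl) N,N-bis((S)-1-phenylethyl)phosphoramidite, 10 mol%], CH2Cl2–Et2O, slow addition of 9, −78 → −50 °C, to about 45% conversion; aq NaHCO3
Reagents that add atoms: none
Why: Proposed new method: a monovalent copper (1-ethoxyvinyl) species (an acetyl anion equivalent) adds to the unsubstituted alkene carbon C3 of 7 on the face anti to the oxygen bridge (allyl trivalent copper intermediate, magnesium activating the bridge), the alkene shifts to C1=C2 and the C1–O bond next to the methyl-bearing carbon breaks, so C4 keeps its oxygen and becomes the carbinol C1 of 10 while the acyl surrogate sits trans to it on C2; the chiral phosphoramidite, which on meso oxabenzonorbornadienes selects one enantiotopic alkene terminus, should let only (1R,4S)-7 react at its unhindered terminus (kinetic resolution: the carbinol carbon stays S, C2 is formed R, unreacted (1S,4R)-enriched 7 is recovered for step 5); closest known reactions are copper/phosphoramidite-catalysed anti-selective asymmetric ring openings of oxabenzonorbornadienes with dialkylzinc, Grignard and organolithium reagents and SN2′ substitutions of (α-alkoxyvinyl)cuprates.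

Step 5
Reactants: 7 rac-(1R,4S)-6-bromo-5-(1-ethoxyethoxy)-2-methyl-1,4-dihydro-1,4-epoxynaphthalene (material recovered from step 4, topped up with racemate); 9 bromo(1-ethoxyethenyl)magnesium (1.5 equiv)
Product: 14 1-(7-bromo-1,8-dihydroxy-3-methylnaphthalen-2-yl)ethan-1-one, via (1R,2S)-carbinol magnesium alkoxide 11 (not isolated), via 2H-naphthalen-1-one 12 (not isolated), via naphthol enol ether 13 (not isolated)
Conditions: CuCl (10 mol%), PPh3 (10 mol%), Et2O–toluene, −20 → 20 °C; PhCHO (3 equiv), 20 °C; then 2 M HCl, THF, 20 °C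
Reagents that add atoms: water, O
Why: Proposed new method: the same acetyl anion equivalent in the known achiral CuCl/PPh3 anti-SN2′ opening with Grignard reagents gives alkoxide 11 (configuration irrelevant), whose benzylic hydride passes to benzaldehyde (magnesium Oppenauer oxidation); ketone 12 enolises irreversibly to naphthoxide 13 and aqueous acid hydrolyses the enol ether to the acetyl group and removes the acetal, erasing both stereocentres.

Step 6
Reactants: 10 (1S,2R)-7-bromo-2-(1-ethoxyethenyl)-8-(1-ethoxyethoxy)-3-methyl-1,2-dihydronaphthalen-1-ol; 14 1-(7-bromo-1,8-dihydroxy-3-methylnaphthalen-2-yl)ethan-1-one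
Product: 16 1-{7-[(7R,8S)-7-(1-ethoxyethenyl)-1-(1-ethoxyethoxy)-8-hydroxy-6-methyl-7,8-dihydronaphthalen-2-yl]-1,8-dihydroxy-3-methylnaphthalen-2-yl}ethan-1-one, via pinacol boronate 15 (not isolated)
Conditions: 10, B2pin2 (1.1 equiv), Pd2(dba)3 (2 mol%), XPhos (8 mol%), KOAc, 1,4-dioxane, 90 °C; then 14 (1.2 equiv), aq K3PO4, 70 °C
Reagents that add atoms: none
Why: One-pot Miyaura borylation and Suzuki–Miyaura coupling; enol ether, acetal and carbinol are base-stable so C1 and C2 are untouched, free phenols are tolerated, and the biaryl axis (one ortho substituent per ring) is not a stereo element.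

Step 7
Reactants: 16 1-{7-[(7R,8S)-7-(1-ethoxyethenyl)-1-(1-ethoxyethoxy)-8-hydroxy-6-methyl-7,8-dihydronaphthalen-2-yl]-1,8-dihydroxy-3-methylnaphthalen-2-yl}ethan-1-one
Product: 17 1-{7-[(7R,8S)-7-acetyl-1,8-dihydroxy-6-methyl-7,8-dihydronaphthalen-2-yl]-1,8-dihydroxy-3-methylnaphthalen-2-yl}ethan-1-one (the target; (1S,2R) in the numbering of the target SMILES)
Conditions: 0.02 M HCl, THF–H2O (3:1), 0 → 10 °C, about 1 h; pH 7 phosphate buffer
Reagents that add atoms: water, O
Why: Specific-acid hydrolysis: the 2-alkoxypropene-type enol ether is cleaved within minutes and the aryl acetal within the hour, which should be far faster than acid-catalysed enolisation at C2 or ionisation at C1, so neither stereocentre is touched and the trans hydroxy ketone is not dehydrated to the naphthalene.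

## Compound list

1 | 2-bromo-5-fluorophenol | Oc1cc(F)ccc1Br | starting material
2 | ethyl vinyl ether | C=COCC | starting material
3 | 1-bromo-2-(1-ethoxyethoxy)-4-fluorobenzene | CCOC(C)Oc1cc(F)ccc1Br | intermediate
4 | 3-methylfuran | Cc1ccoc1 | starting material
5 | [3-bromo-2-(1-ethoxyethoxy)-6-fluorophenyl]lithium | [Li]c1c(F)ccc(Br)c1OC(C)OCC | intermediate (not isolated)
6 | 4-bromo-3-(1-ethoxyethoxy)benzyne | CCOC(C)OC1=C(Br)C=CC#C1 | intermediate (not isolated)
7 | rac-(1R,4S)-6-bromo-5-(1-ethoxyethoxy)-2-methyl-1,4-dihydro-1,4-epoxynaphthalene (racemate; SMILES shows the (1R,4S) enantiomer consumed in step 4) | Brc1ccc2c(c1OC(C)OCC)[C@@H]3C=C(C)[C@H]2O3 | intermediate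
8 | (1-ethoxyethenyl)lithium | [Li]C(=C)OCC | intermediate (not isolated)
9 | bromo(1-ethoxyethenyl)magnesium (titrated stock solution) | C=C(OCC)[Mg]Br | intermediate
10 | (1S,2R)-7-bromo-2-(1-ethoxyethenyl)-8-(1-ethoxyethoxy)-3-methyl-1,2-dihydronaphthalen-1-ol | Brc1ccc2c(c1OC(C)OCC)[C@@H](O)[C@H](C(=C)OCC)C(C)=C2 | intermediate
11 | (1R,2S)-7-bromo-2-(1-ethoxyethenyl)-8-(1-ethoxyethoxy)-3-methyl-1,2-dihydronaphthalen-1-ol (present as its bromomagnesium alkoxide; either enantiomer serves) | Brc1ccc2c(c1OC(C)OCC)[C@H](O)[C@@H](C(=C)OCC)C(C)=C2 | intermediate (not isolated)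
12 | (2R)-7-bromo-2-(1-ethoxyethenyl)-8-(1-ethoxyethoxy)-3-methylnaphthalen-1(2H)-one | Brc1ccc2c(c1OC(C)OCC)C(=O)[C@@H](C(=C)OCC)C(C)=C2 | intermediate (not isolated)
13 | 7-bromo-2-(1-ethoxyethenyl)-8-(1-ethoxyethoxy)-3-methylnaphthalen-1-ol (present as its magnesium naphthoxide) | CCOC(=C)c1c(C)cc2ccc(Br)c(OC(C)OCC)c2c1O | intermediate (not isolated)
14 | 1-(7-bromo-1,8-dihydroxy-3-methylnaphthalen-2-yl)ethan-1-one | CC(=O)c1c(C)cc2ccc(Br)c(O)c2c1O | intermediate
15 | (1S,2R)-2-(1-ethoxyethenyl)-8-(1-ethoxyethoxy)-3-methyl-7-(4,4,5,5-tetramethyl-1,3,2-dioxaborolan-2-yl)-1,2-dihydronaphthalen-1-ol | CC1(C)OB(OC1(C)C)c1ccc2c(c1OC(C)OCC)[C@@H](O)[C@H](C(=C)OCC)C(C)=C2 | intermediate (not isolated)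
16 | 1-{7-[(7R,8S)-7-(1-ethoxyethenyl)-1-(1-ethoxyethoxy)-8-hydroxy-6-methyl-7,8-dihydronaphthalen-2-yl]-1,8-dihydroxy-3-methylnaphthalen-2-yl}ethan-1-one | CC(=O)c1c(C)cc2ccc(-c3ccc4c(c3OC(C)OCC)[C@@H](O)[C@H](C(=C)OCC)C(C)=C4)c(O)c2c1O | intermediate
17 | 1-{7-[(7R,8S)-7-acetyl-1,8-dihydroxy-6-methyl-7,8-dihydronaphthalen-2-yl]-1,8-dihydroxy-3-methylnaphthalen-2-yl}ethan-1-one | CC(=O)c1c(C)cc2ccc(-c3ccc4c(c3O)[C@@H](O)[C@H](C(C)=O)C(C)=C4)c(O)c2c1O | target

## Step count and risks

Total steps: 7. Longest linear sequence: 5 steps (1 → 2 → 4 → 6 → 7; the branch through step 5 is equally long, and step 3 is a one-step reagent branch feeding steps 4 and 5).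

Most likely to fail:

Step 4. The (1-ethoxyvinyl)copper transfer is untested on oxabicycles and the selectivity factor of the resolution is unknown. The fallback sets out from 7 and comes back at 10. All of racemic 7 is opened with 9 under the achiral CuCl/PPh3 conditions of step 5 with an aqueous NaHCO3 quench, giving the racemic trans-carbinol, that is the 1:1 mixture of 10 and 11. This is resolved by non-enzymatic acylative kinetic resolution of the benzylic alcohol (chiral isothiourea catalyst homobenzotetramisole, 2-phenyl-3,4-dihydro-2H-pyrimido[2,1-b]benzothiazole, propanoic anhydride, iPr2NEt, CHCl3, 0 °C; catalyst antipode chosen in a pilot so that 11 reacts). Unreacted 10 is separated from (1R,2S)-7-bromo-2-(1-ethoxyethenyl)-8-(1-ethoxyethoxy)-3-methyl-1,2-dihydronaphthalen-1-yl propanoate F1. F1 is returned to 11 with K2CO3 in methanol; 11 is then deprotonated with EtMgBr in THF and carried through the benzaldehyde oxidation and acid hydrolysis of step 5 to 14. The stereo-determining event thus moves from the C–C bond formation to an O-acylation; the same resolution can also polish the ee of 10 from the main route.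

Step 5. The in-flask hydride transfer to benzaldehyde may be slow or accompanied by addition chemistry of the naphthoxide. The fallback sets out from 7 and comes back at 14. The ring opening is quenched with aqueous NaHCO3 and carbinol 11 is isolated. It is then dehydrogenated catalytically (RuCl2(PPh3)3, K2CO3, acetone, 56 °C, transfer dehydrogenation) through 12 to 13, and 13 is hydrolysed with dilute HCl in THF to 14. The oxidation thus becomes a separate, catalytic step on an isolated alcohol.

Step 6. The doubly ortho-oxygenated boronate 15 may protodeboronate, or the free carbinol of 10 may suffer under two palladium stages. The fallback sets out from 14 and comes back at 16. The roles are reversed: the robust fragment 14 is borylated separately (B2pin2, Pd(dppf)Cl2, KOAc, dioxane, 90 °C) to 1-[1,8-dihydroxy-3-methyl-7-(4,4,5,5-tetramethyl-1,3,2-dioxaborolan-2-yl)naphthalen-2-yl]ethan-1-one F2, which is purified and used in excess. It is coupled with bromide 10 as the electrophile (Pd(OAc)2, SPhos, K3PO4, toluene–water, 60 °C), so the chiral fragment sees a single, short palladium stage.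

Further compounds

F1 | step 4 | (1R,2S)-7-bromo-2-(1-ethoxyethenyl)-8-(1-ethoxyethoxy)-3-methyl-1,2-dihydronaphthalen-1-yl propanoate | Brc1ccc2c(c1OC(C)OCC)[C@H](OC(=O)CC)[C@@H](C(=C)OCC)C(C)=C2
F0 | step 5 | none | none
F2 | step 6 | 1-[1,8-dihydroxy-3-methyl-7-(4,4,5,5-tetramethyl-1,3,2-dioxaborolan-2-yl)naphthalen-2-yl]ethan-1-one | CC(=O)c1c(C)cc2ccc(B3OC(C)(C)C(C)(C)O3)c(O)c2c1O
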